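## Retrosynthetic overview

1. The quinone comes last. It arises by para-oxidation of the 2'-phenol of ring B in the (3R)-2',4',7-trihydroxy-5-methoxy-6,3'-diprenylisoflavan, which is released from its tri-MOM ether. Both prenyl groups and the 5-OMe group are carried from the start.
2. The key disconnection is the C3–C4 bond of the pyran ring (O1, C2, C3, C4, C4a, C8a). An NH placed between C3 and C4 gives a seven-membered (3R)-2,3,4,5-tetrahydro-1,4-benzoxazepine, which is contracted by nitrogen deletion (loss of N2 from its isodiazene).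
3. The enabling feature is double benzylic activation. C4 is benzylic to ring A (on C4a, ortho to C8a–O1 and C5–OMe, para to C7–O). C3 is benzylic to ring B (on C1', ortho/para to the 2'- and 4'-oxygens). Both C–N bonds of the isodiazene therefore break easily, and O1, C2, C4a and C8a stay as spectators that hold the carbon pair together.
4. The benzoxazepine comes from Staudinger/aza-Wittig/reduction of an azido aldehyde. That comes from an (S)-carbinol by one SN2 inversion, and the carbinol from a salicylaldehyde and an (S)-chlorohydrin (C3 set by asymmetric transfer hydrogenation). Only C–O and C–N bonds join the two halves before the key step.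
5. Ring order: rings A and B are bought. The seven-membered O,N-ring forms in step 10, the pyran ring by contraction in step 11, and the quinone from ring B in step 13.

Key step: step 11

Remark: flavonoid numbering is used (O1, C2, C3, C4, C4a, C5–C8, C8a; primed numbers for ring B). Prenyl = 3-methylbut-2-en-1-yl, MOM = methoxymethyl, ArB = 2,4-bis(methoxymethoxy)-3-prenylphenyl. C3 of the target is R (C2 > C1' > C4 > H).

## Route

Step 1
Reactants: 1 2,4,6-trihydroxybenzaldehyde
Product: 2 2,4,6-trihydroxy-3-prenylbenzaldehyde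
Conditions: prenyl bromide (1 equiv), KOH, H2O, 0 °C to rt
Reagents that add atoms: prenyl bromide (1-bromo-3-methylbut-2-ene), CC(C)=CCBr
Why: C-alkylation of an acylphloroglucinol phenoxide (ambident phenolate, C-attack favoured in water) should work because C3 and C5 of 1 are equivalent, so mono-prenylation can give only one regioisomer.

Step 2
Reactants: 2 2,4,6-trihydroxy-3-prenylbenzaldehyde
Product: 3 2,6-dihydroxy-4-(methoxymethoxy)-3-prenylbenzaldehyde
Conditions: MOMCl (1.05 equiv), K2CO3, acetone, 0 °C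
Reagents that add atoms: chloromethyl methyl ether (MOMCl), COCCl
Why: In this Williamson-type etherification the 4-OH, para to the formyl group, is the most acidic hydroxyl and the only one not hydrogen-bonded to C=O, so one equivalent of MOMCl should go there.

Step 3
Reactants: 4 resorcinol
Product: 5 1,3-bis(methoxymethoxy)benzene
Conditions: NaH, MOMCl (2.2 equiv), DMF, 0 °C to rt
Reagents that add atoms: chloromethyl methyl ether (MOMCl), COCCl
Why: This is a double Williamson-type O-alkylation of the bis-phenoxide, with no competing site.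

Step 4
Reactants: 5 1,3-bis(methoxymethoxy)benzene
Product: 7 1,3-bis(methoxymethoxy)-2-prenylbenzene, via aryllithium 6 (not isolated)
Conditions: n-BuLi, THF, 0 °C to rt; CuBr·SMe2 (cat.), prenyl bromide, −78 °C to rt
Reagents that add atoms: prenyl bromide, CC(C)=CCBr
Why: Directed ortho-metalation takes place at C2 between the two MOM ethers, and the aryl metal is alkylated at the primary carbon of the allylic bromide (SN2, with Cu(I) suppressing SN2').

Step 5
Reactants: 7 1,3-bis(methoxymethoxy)-2-prenylbenzene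
Product: 9 1-ArB-2-chloroethan-1-one, via aryllithium 8 (not isolated)
Conditions: n-BuLi, TMEDA, THF, 0 °C; ClCH2C(O)N(OMe)Me, −78 °C; then H2O
Reagents that add atoms: 2-chloro-N-methoxy-N-methylacetamide, CON(C)C(=O)CCl
Why: A second directed ortho-metalation next to a MOM ether (C4 and C6 are equivalent) is followed by a Weinreb ketone synthesis, whose chelated adduct prevents over-addition and keeps the C–Cl bond.

Step 6
Reactants: 9 1-ArB-2-chloroethan-1-one
Product: 10 (1S)-1-ArB-2-chloroethan-1-ol
Conditions: [Cp*RhCl((R,R)-TsDPEN)] (cat.), HCO2H/Et3N 5:2, EtOAc, rt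
Reagents that add atoms: none
Why: In this Noyori–Ikariya asymmetric transfer hydrogenation the (R,R)-catalyst delivers hydride to the face that gives (S)-2-chloro-1-arylethanols, which sets the future C3 stereocentre and leaves the isolated prenyl alkene alone.

Step 7
Reactants: 3 2,6-dihydroxy-4-(methoxymethoxy)-3-prenylbenzaldehyde; 10 (1S)-1-ArB-2-chloroethan-1-ol
Product: 12 2-[(2S)-2-ArB-2-hydroxyethoxy]-6-hydroxy-4-(methoxymethoxy)-5-prenylbenzaldehyde, via oxirane 11 (not isolated)
Conditions: K2CO3, DMF, 60 °C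
Reagents that add atoms: none
Why: Base closes 10 to oxirane 11 without touching the stereocentre, and the less hindered phenoxide of 3 (next to C–H, not the one between CHO and prenyl) opens it at the terminal carbon (SN2 epoxide opening), so the carbinol configuration is retained and the O1–C2 bond is made.

Step 8
Reactants: 12 2-[(2S)-2-ArB-2-hydroxyethoxy]-6-hydroxy-4-(methoxymethoxy)-5-prenylbenzaldehyde
Product: 13 2-[(2S)-2-ArB-2-hydroxyethoxy]-6-methoxy-4-(methoxymethoxy)-5-prenylbenzaldehyde
Conditions: MeI, K2CO3, DMF, 40 °C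
Reagents that add atoms: iodomethane, CI
Why: This Williamson methylation takes the last, hydrogen-bonded phenol, and the secondary alcohol is not deprotonated by carbonate.

Step 9
Reactants: 13 2-[(2S)-2-ArB-2-hydroxyethoxy]-6-methoxy-4-(methoxymethoxy)-5-prenylbenzaldehyde
Product: 15 2-[(2R)-2-azido-2-ArB-ethoxy]-6-methoxy-4-(methoxymethoxy)-5-prenylbenzaldehyde, via phosphate ester 14 (not isolated)
Conditions: (PhO)2P(O)N3, DBU, toluene, 0 °C to rt
Reagents that add atoms: diphenylphosphoryl azide, [N-]=[N+]=NP(=O)(Oc1ccccc1)Oc1ccccc1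
Why: Phosphate activation and SN2 displacement by azide (DPPA/DBU azidation) in a non-polar solvent should invert the carbinol carbon, turning (S)-OH into (R)-N3.

Step 10
Reactants: 15 2-[(2R)-2-azido-2-ArB-ethoxy]-6-methoxy-4-(methoxymethoxy)-5-prenylbenzaldehyde
Product: 18 (3R)-3-ArB-6-methoxy-8-(methoxymethoxy)-7-prenyl-2,3,4,5-tetrahydro-1,4-benzoxazepine, via iminophosphorane 16 (not isolated), via cyclic aldimine 17 (not isolated)
Conditions: PPh3, toluene, rt to 80 °C; then NaBH4, MeOH, 0 °C
Reagents that add atoms: none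
Why: A Staudinger reaction, an intramolecular aza-Wittig reaction with the ortho-formyl group (which closes the seven-membered ring) and borohydride reduction of the aldimine follow one another, and C3 takes no part in any of them.

Step 11
Reactants: 18 (3R)-3-ArB-6-methoxy-8-(methoxymethoxy)-7-prenyl-2,3,4,5-tetrahydro-1,4-benzoxazepine
Product: 21 (3R)-3-ArB-5-methoxy-7-(methoxymethoxy)-6-prenylchromane, via N-aminoamide 19 (not isolated), via isodiazene 20 (not isolated)
Conditions: N-(benzyloxy)-N-(pivaloyloxy)-4-(trifluoromethyl)benzamide (1.5 equiv), THF, 45 °C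
Reagents that add atoms: none
Why: N4 of 18 displaces pivalate at the electrophilic nitrogen of the anomeric amide to give 19, which collapses by a HERON-type shift of the benzyloxy group from nitrogen to the acyl carbon into benzyl 4-(trifluoromethyl)benzoate and isodiazene 20; 20 loses N2, and the C3/C5 carbon pair left behind couples to form the C3–C4 bond of the pyran ring. The closest known reaction type is the nitrogen deletion of secondary amines through 1,1-diazenes, established for dibenzylic amines and for ring contraction of cyclic alpha-aryl amines, seven- to six-membered cases included. The six-membered ring closes by recombination of a singlet benzylic radical pair whose two centres were bonded to the same nitrogen and stay tied through C2, O1, C8a and C4a, so the closure is an in-cage 1,6-coupling with no approach problem. C3 is the only stereocentre and is controlled by the substrate: the configuration set in steps 6 and 9 should be carried over with retention (3R in 18 to 3R in 21, C4 taking the place of N4), because coupling at the birth geometry is expected to be faster than rotation about C3–C1' and C3–C2, as in the stereospecific contractions of alpha,alpha'-diaryl cyclic 1,1-diazenes. The step needs N2 loss and coupling to outrun tautomerisation of 20 to a hydrazone, beta-scission of the C2–O1 bond and radical addition to the prenyl groups. Double benzylic activation (trioxygenated ring A at C5 of 18, dioxygenated ring B at C3) secures fast N2 loss at 45 °C, the prenyl alkenes sit meta to the carbons that carry the reacting centres and out of reach, and the neutral medium leaves MOM ethers, aryl ethers and alkenes untouched.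

Step 12
Reactants: 21 (3R)-3-ArB-5-methoxy-7-(methoxymethoxy)-6-prenylchromane
Product: 22 4-[(3R)-7-hydroxy-5-methoxy-6-prenylchroman-3-yl]-2-prenylbenzene-1,3-diol
Conditions: HCl (1 M aq., cat.), MeOH, 40 °C
Reagents that add atoms: none
Why: Acid-catalysed acetal exchange of the three MOM ethers with methanol is run mild and short enough that the aryl methyl ether survives and the ortho-prenylphenols do not cyclise.

Step 13
Reactants: 22 4-[(3R)-7-hydroxy-5-methoxy-6-prenylchroman-3-yl]-2-prenylbenzene-1,3-diol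
Product: 23 target, 2-hydroxy-5-[(3R)-7-hydroxy-5-methoxy-6-prenylchroman-3-yl]-3-prenylcyclohexa-2,5-diene-1,4-dione
Conditions: (KSO3)2NO (2.5 equiv), KH2PO4 buffer, acetone/H2O, rt
Reagents that add atoms: potassium nitrosodisulfonate (Fremy's salt), [K+].[K+].[O]N(S(=O)(=O)[O-])S(=O)(=O)[O-]
Why: In this Teuber oxidation the 2'-OH is the only phenol with a free para position (C5'–H; the para positions of 4'-OH and 7-OH are C1' and C4a), so the more electron-rich resorcinol ring B should give the 2',5'-quinone with 4'-OH left as the hydroxyquinone, and C3 is not touched.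

## Compound list

1 | 2,4,6-trihydroxybenzaldehyde | O=Cc1c(O)cc(O)cc1O | starting material
2 | 2,4,6-trihydroxy-3-prenylbenzaldehyde | O=Cc1c(O)cc(O)c(CC=C(C)C)c1O | intermediate
3 | 2,6-dihydroxy-4-(methoxymethoxy)-3-prenylbenzaldehyde | O=Cc1c(O)cc(OCOC)c(CC=C(C)C)c1O | intermediate
4 | resorcinol | Oc1cccc(O)c1 | starting material
5 | 1,3-bis(methoxymethoxy)benzene | COCOc1cccc(OCOC)c1 | intermediate
6 | [2,6-bis(methoxymethoxy)phenyl]lithium | [Li]c1c(OCOC)cccc1OCOC | intermediate
7 | 1,3-bis(methoxymethoxy)-2-prenylbenzene | COCOc1cccc(OCOC)c1CC=C(C)C | intermediate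
8 | [2,4-bis(methoxymethoxy)-3-prenylphenyl]lithium | [Li]c1ccc(OCOC)c(CC=C(C)C)c1OCOC | intermediate
9 | 1-[2,4-bis(methoxymethoxy)-3-prenylphenyl]-2-chloroethan-1-one | O=C(CCl)c1ccc(OCOC)c(CC=C(C)C)c1OCOC | intermediate
10 | (1S)-1-[2,4-bis(methoxymethoxy)-3-prenylphenyl]-2-chloroethan-1-ol | O[C@H](CCl)c1ccc(OCOC)c(CC=C(C)C)c1OCOC | intermediate
11 | (2S)-2-[2,4-bis(methoxymethoxy)-3-prenylphenyl]oxirane | O1C[C@@H]1c2ccc(OCOC)c(CC=C(C)C)c2OCOC | intermediate
12 | 2-[(2S)-2-ArB-2-hydroxyethoxy]-6-hydroxy-4-(methoxymethoxy)-5-prenylbenzaldehyde | O[C@H](COc1cc(OCOC)c(CC=C(C)C)c(O)c1C=O)c1ccc(OCOC)c(CC=C(C)C)c1OCOC | intermediate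
13 | 2-[(2S)-2-ArB-2-hydroxyethoxy]-6-methoxy-4-(methoxymethoxy)-5-prenylbenzaldehyde | O[C@H](COc1cc(OCOC)c(CC=C(C)C)c(OC)c1C=O)c1ccc(OCOC)c(CC=C(C)C)c1OCOC | intermediate
14 | diphenyl phosphate ester of 13, (S) | O=P(Oc1ccccc1)(Oc1ccccc1)O[C@H](COc1cc(OCOC)c(CC=C(C)C)c(OC)c1C=O)c1ccc(OCOC)c(CC=C(C)C)c1OCOC | intermediate
15 | 2-[(2R)-2-azido-2-ArB-ethoxy]-6-methoxy-4-(methoxymethoxy)-5-prenylbenzaldehyde | [N-]=[N+]=N[C@@H](COc1cc(OCOC)c(CC=C(C)C)c(OC)c1C=O)c1ccc(OCOC)c(CC=C(C)C)c1OCOC | intermediate
16 | (R)-N-(triphenylphosphoranylidene)amine derived from 15 | c1ccccc1P(c1ccccc1)(c1ccccc1)=N[C@@H](COc1cc(OCOC)c(CC=C(C)C)c(OC)c1C=O)c1ccc(OCOC)c(CC=C(C)C)c1OCOC | intermediate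
17 | (3R)-3-ArB-6-methoxy-8-(methoxymethoxy)-7-prenyl-2,3-dihydro-1,4-benzoxazepine | C1=N[C@H](c3ccc(OCOC)c(CC=C(C)C)c3OCOC)COc2cc(OCOC)c(CC=C(C)C)c(OC)c12 | intermediate
18 | (3R)-3-ArB-6-methoxy-8-(methoxymethoxy)-7-prenyl-2,3,4,5-tetrahydro-1,4-benzoxazepine | C1N[C@H](c3ccc(OCOC)c(CC=C(C)C)c3OCOC)COc2cc(OCOC)c(CC=C(C)C)c(OC)c12 | intermediate
19 | N4-[N-(benzyloxy)-4-(trifluoromethyl)benzamido] derivative of 18 | C1N(N(OCc4ccccc4)C(=O)c4ccc(cc4)C(F)(F)F)[C@H](c3ccc(OCOC)c(CC=C(C)C)c3OCOC)COc2cc(OCOC)c(CC=C(C)C)c(OC)c12 | intermediate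
20 | N4-isodiazene (1,1-diazene) of 18 | C1[N+](=[N-])[C@H](c3ccc(OCOC)c(CC=C(C)C)c3OCOC)COc2cc(OCOC)c(CC=C(C)C)c(OC)c12 | intermediate
21 | (3R)-3-ArB-5-methoxy-7-(methoxymethoxy)-6-prenylchromane | C1[C@H](c3ccc(OCOC)c(CC=C(C)C)c3OCOC)COc2cc(OCOC)c(CC=C(C)C)c(OC)c12 | intermediate
22 | 4-[(3R)-7-hydroxy-5-methoxy-6-prenylchroman-3-yl]-2-prenylbenzene-1,3-diol | C1[C@H](c3ccc(O)c(CC=C(C)C)c3O)COc2cc(O)c(CC=C(C)C)c(OC)c12 | intermediate
23 | 2-hydroxy-5-[(3R)-7-hydroxy-5-methoxy-6-prenylchroman-3-yl]-3-prenylcyclohexa-2,5-diene-1,4-dione | COc1c(CC=C(C)C)c(O)cc2c1C[C@H](C1=CC(=O)C(O)=C(CC=C(C)C)C1=O)CO2 | target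

## Step count and risks

Total step count: 13. Longest linear sequence: 11 (steps 3–13).

Steps most likely to fail:

**1. Step 11.** The carbon pair may relax (rotation at C3) before it couples, which would erode the stereochemical memory. The isodiazene may also be diverted by tautomerisation or fragmentation.

The fallback expels oxygen instead of nitrogen, through an anionic [1,2]-Wittig ring contraction. It needs the opposite carbinol configuration because no inversion intervenes. It sets out from 9 and returns at 21.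

Transfer hydrogenation of 9 with the (S,S)-catalyst gives the (1R)-chlorohydrin F1. K2CO3/DMF and phenol 3 convert it through the (2R)-oxirane F2 into the (R)-hydroxy ether F3. MeI/K2CO3 gives the methyl ether F4, and NaBH4 gives the diol F5. PPTS in dilute CH2Cl2 ionises only the trioxygenated benzylic alcohol, which is captured by the secondary hydroxyl to give the (3R)-2,3-dihydro-5H-1,4-benzodioxepine F6. Excess n-BuLi (THF, −78 to 0 °C) deprotonates C5, and C3 migrates from oxygen to C5 with retention to give the isoflavan-4-ol F7. Et3SiH/BF3·OEt2 at −78 °C then removes the benzylic hydroxyl and gives 21.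

**2. Step 9.** The electron-rich benzylic phosphate may ionise (SN1 leakage, participation of the neighbouring 2'-oxygen), which would spoil the clean inversion.

In the fallback the C3–N stereocentre is set by auxiliary-controlled reduction instead of substitution. It sets out from 13 and returns at 18.

HC(OMe)3 with catalytic PPTS masks the aldehyde as the dimethyl acetal F8. Dess–Martin periodinane gives the aryloxy ketone F9. (S)-tert-Butanesulfinamide with Ti(OEt)4 gives the N-sulfinyl ketimine F10. NaBH4 at low temperature gives the (R)-configured sulfinamide F11; L-Selectride would give the opposite sense if needed. Brief HCl/MeOH removes the auxiliary and the acetal to give the amino aldehyde F12. F12 condenses at once to 17 and is reduced with NaBH4 to 18.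

**3. Step 13.** Hydrogen abstraction may be unselective (ring A phenol), and the hydroxyquinone may be over-oxidised by the radical oxidant.

The fallback uses two-electron para-hydroxylation instead of radical oxidation. It sets out from 22 and returns at 23.

Elbs persulfate oxidation (K2S2O8, aq. KOH, 0 °C to rt) attacks the only free para position and gives the 5'-sulfate F13. Dilute acid hydrolysis gives the 2',4',5'-triol F14. Air or Ag2O then oxidises F14 to 23.

## Further compounds

F1 | step 11 | (1R)-1-[2,4-bis(methoxymethoxy)-3-prenylphenyl]-2-chloroethan-1-ol | O[C@@H](CCl)c1ccc(OCOC)c(CC=C(C)C)c1OCOC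
F2 | step 11 | (2R)-2-[2,4-bis(methoxymethoxy)-3-prenylphenyl]oxirane | O1C[C@H]1c2ccc(OCOC)c(CC=C(C)C)c2OCOC
F3 | step 11 | 2-[(2R)-2-ArB-2-hydroxyethoxy]-6-hydroxy-4-(methoxymethoxy)-5-prenylbenzaldehyde | O[C@@H](COc1cc(OCOC)c(CC=C(C)C)c(O)c1C=O)c1ccc(OCOC)c(CC=C(C)C)c1OCOC
F4 | step 11 | 2-[(2R)-2-ArB-2-hydroxyethoxy]-6-methoxy-4-(methoxymethoxy)-5-prenylbenzaldehyde | O[C@@H](COc1cc(OCOC)c(CC=C(C)C)c(OC)c1C=O)c1ccc(OCOC)c(CC=C(C)C)c1OCOC
F5 | step 11 | (1R)-1-ArB-2-[2-(hydroxymethyl)-3-methoxy-5-(methoxymethoxy)-4-prenylphenoxy]ethan-1-ol | O[C@@H](COc1cc(OCOC)c(CC=C(C)C)c(OC)c1CO)c1ccc(OCOC)c(CC=C(C)C)c1OCOC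
F6 | step 11 | (3R)-3-ArB-6-methoxy-8-(methoxymethoxy)-7-prenyl-2,3-dihydro-5H-1,4-benzodioxepine | C1O[C@H](c3ccc(OCOC)c(CC=C(C)C)c3OCOC)COc2cc(OCOC)c(CC=C(C)C)c(OC)c12
F7 | step 11 | (3R)-3-ArB-5-methoxy-7-(methoxymethoxy)-6-prenylchroman-4-ol (C4 epimers) | OC1[C@H](c3ccc(OCOC)c(CC=C(C)C)c3OCOC)COc2cc(OCOC)c(CC=C(C)C)c(OC)c12
F8 | step 9 | (1S)-1-ArB-2-[2-(dimethoxymethyl)-3-methoxy-5-(methoxymethoxy)-4-prenylphenoxy]ethan-1-ol | O[C@H](COc1cc(OCOC)c(CC=C(C)C)c(OC)c1C(OC)OC)c1ccc(OCOC)c(CC=C(C)C)c1OCOC
F9 | step 9 | 1-ArB-2-[2-(dimethoxymethyl)-3-methoxy-5-(methoxymethoxy)-4-prenylphenoxy]ethan-1-one | O=C(COc1cc(OCOC)c(CC=C(C)C)c(OC)c1C(OC)OC)c1ccc(OCOC)c(CC=C(C)C)c1OCOC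
F10 | step 9 | (S)-N-tert-butanesulfinyl ketimine of F9 | CC(C)(C)[S@](=O)N=C(COc1cc(OCOC)c(CC=C(C)C)c(OC)c1C(OC)OC)c1ccc(OCOC)c(CC=C(C)C)c1OCOC
F11 | step 9 | (S)-N-{(1R)-1-ArB-2-[2-(dimethoxymethyl)-3-methoxy-5-(methoxymethoxy)-4-prenylphenoxy]ethyl}-2-methylpropane-2-sulfinamide | CC(C)(C)[S@](=O)N[C@@H](COc1cc(OCOC)c(CC=C(C)C)c(OC)c1C(OC)OC)c1ccc(OCOC)c(CC=C(C)C)c1OCOC
F12 | step 9 | 2-[(2R)-2-amino-2-ArB-ethoxy]-6-methoxy-4-(methoxymethoxy)-5-prenylbenzaldehyde | N[C@@H](COc1cc(OCOC)c(CC=C(C)C)c(OC)c1C=O)c1ccc(OCOC)c(CC=C(C)C)c1OCOC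
F13 | step 13 | potassium 2,4-dihydroxy-5-[(3R)-7-hydroxy-5-methoxy-6-prenylchroman-3-yl]-3-prenylphenyl sulfate | C1[C@H](c3cc(OS(=O)(=O)[O-])c(O)c(CC=C(C)C)c3O)COc2cc(O)c(CC=C(C)C)c(OC)c12.[K+]
F14 | step 13 | 5-[(3R)-7-hydroxy-5-methoxy-6-prenylchroman-3-yl]-3-prenylbenzene-1,2,4-triol | C1[C@H](c3cc(O)c(O)c(CC=C(C)C)c3O)COc2cc(O)c(CC=C(C)C)c(OC)c12
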